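A rate in direct proportion to the X charged cannot do what the red run does.

the same everywhere: J 200 mM (held)

|  | G | Z | X | remark |
|---|---|---|---|---|
| blue | 1 M | 1 M | 1.1 mM | run made earlier |
| red | 1 M | 1 M | 4.6 mM | run made earlier |
| green | 1.5 M | 1.5 M | 2.3 mM | run made earlier |
| flask | 1.0 M | 1.0 M | 2.3 mM |  |

- blue (time / s: Q / %, G / %): 10.0: 0.4, 49.8; 12.0: 0.8, 48.5; 15.0: 1.2, 48.9; 25.0: 2.4, 48.1; 40.0: 3.9, 46.8; 60.0: 5.1, 44.2; 90.0: 8.5, 41.5
- red (time / s: Q / %, G / %): 12.0: 2.1, 47.5; 25.0: 5.9, 44.6; 40.0: 9.7, 40.6; 50.0: 10.7, 39.0; 60.0: 13.1, 38.6; 80.0: 15.1, 35.5; 90.0: 16.2, 34.1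
- green (time / s: Q / %, G / %): 20.0: 3.4, 47.3; 40.0: 5.5, 45.0; 50.0: 6.3, 42.5; 80.0: 9.7, 39.0; 90.0: 11.7, 37.8

(standard deviation of a reading: 0.5 percentage points)

- X is single-handed; G and Z are mirror images of each other, charged as a racemate, each of them at the stated concentration
- at the start none of J is in solution

1. factor on the rate of making Q when 20% of the G and Z together are converted if X is charged twice over
2. factor on the rate when 20% of the G and Z together are converted if X is charged at 12 mM instead

I read the row at 40.0 s, where all runs have a reading. Q stands at 3.9% in blue, 5.5% in green and 9.7% in red. Red is charged with 4.18 times the X of blue but reads 2.49 times its Q, which is less.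

So I carry one reading, the X exponent, an apparent reaction order: the logarithm of the ratio of Q over the logarithm of the ratio of X. The blue and red readings give 0.637, good to about 0.0966. If Q as a fraction of the charge does not change with the larger charge of G, green should read 6.24% with this exponent, so its reading lies 1.48 scatters low. At 90.0 s, the ratio of Q in red to Q in blue is 1.91, so my figures may lean high.

I integrate a first-order loss of G. In this reckoning, the logarithm of the fraction left falls with time multiplied by the X charged raised to the exponent. At one fraction left, the rate goes with the X charged raised to the exponent, and the time goes inversely. For this flask I reckon 1.56 for doubled X and 2.86 for 12 mM.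

The forecast gives 1.45 and 2.4, citing “an apparent order near 0.6”, and its second figure is lower than mine.

The flask gives 1.57 and 2.45.

    2 X → E (k = 2.90 M⁻¹ s⁻¹)
    L + X + Z → X + D (k = 5.70 M⁻² s⁻¹)
    L + X + G → X + Q (k = 14.0 M⁻² s⁻¹)
    J ⇌ L, rate k4*(csat - [L]) (kL = 0.130 s⁻¹)

Twice the X multiplies the time to that conversion by 0.651, and my exponent gives 0.643. The factor at 12 mM corresponds to an exponent of 0.543. In the flask, the first half-life of X by the step to E alone is 1.25 min, shorter than the 1.77 min taken to reach the 20%, and at that conversion X is 41.3% of the catalyst and E 58.7%. With 12 mM, that half-life is 0.239 min, and X at the same conversion is 24.1% of the catalyst.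

The earlier runs and the new flask are simulated with constants of no real substance; noise was put on by code.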